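The seven-membered ring (C1, C5–C10; daucane numbering, C1 = methyl-bearing ring-fusion carbon, C6 and C10 = ester carbons) is formed last, on a cyclopentene from (S)-terpinen-4-ol that already carries C4 (OH, isopropyl). The key step is a rhodium-carbenoid (4+3) annulation: cyclopropanation of the vinyl group C6=C7 of a 2-methyl-1-vinylcyclopentene by an (E)-4-silyloxy vinyldiazoacetate (C8–C9=C10), then boat Cope rearrangement of the cis-divinylcyclopropane. It exploits the 1,4-relation across C7 of C8=C9 and the latent C5=C6 bond: one operation forms C7–C8 and C1–C10 and sets the quaternary C1 and the C10 carbinol. A silicon tether from O10 then delivers H5 and O6.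

Key step: step 7

Remark: (S)-(+)-terpinen-4-ol of high enantiomeric purity, ethyl diazoacetate, (tert-butyldimethylsilyloxy)acetaldehyde and angelic acid are taken as commercial; bicyclic compounds are named with daucane numbering (C1 quaternary ring-fusion carbon bearing C15, C4 carbinol carbon with isopropyl, C5 ring-fusion CH, C8 bearing C14).

Step 1
Reactants: 1 (S)-terpinen-4-ol
Product: 2 (S)-triethyl[(1-isopropyl-4-methylcyclohex-3-en-1-yl)oxy]silane
Conditions: TESOTf, 2,6-lutidine, CH2Cl2, 0 °C to rt
Reagents that add atoms: triethylsilyl trifluoromethanesulfonate, CC[Si](CC)(CC)OS(=O)(=O)C(F)(F)F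
Why: Silyl triflate silylation of the hindered tertiary alcohol under lutidine buffering, which leaves the trisubstituted alkene and the only stereocentre (the future C4) untouched and masks the hydroxyl against retro-aldol, hemiketal formation and later O–H insertion.

Step 2
Reactants: 2 (S)-triethyl[(1-isopropyl-4-methylcyclohex-3-en-1-yl)oxy]silane
Product: 4 (S)-3-isopropyl-6-oxo-3-(triethylsilyloxy)heptanal, via ozonide 3 (not isolated)
Conditions: O3, CH2Cl2, −78 °C; PPh3, −78 °C to rt
Reagents that add atoms: ozone, [O-][O+]=O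
Why: Ozonolysis (Criegee mechanism) of the only C=C bond with reductive cleavage of the ozonide should unmask the methyl ketone (C1) and the aldehyde (C6) without touching the silyl ether or the quaternary stereocentre.

Step 3
Reactants: 4 (S)-3-isopropyl-6-oxo-3-(triethylsilyloxy)heptanal
Product: 6 (R)-5-isopropyl-2-methyl-5-(triethylsilyloxy)cyclopent-1-ene-1-carbaldehyde, via aldol adduct 5 (not isolated)
Conditions: piperidine (0.3 equiv), AcOH (0.3 equiv), toluene, 80 °C
Reagents that add atoms: none
Why: Intramolecular aldol condensation through the piperidine enamine of the aldehyde (attack on the methyl ketone, then dehydration), as in the classical cyclisation of the limonene keto-aldehyde; the O-silylated quaternary centre cannot undergo retro-aldol and the product enal has no α-hydrogen for β-elimination of the silyloxy group.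

Step 4
Reactants: 6 (R)-5-isopropyl-2-methyl-5-(triethylsilyloxy)cyclopent-1-ene-1-carbaldehyde
Product: 7 (R)-triethyl[(1-isopropyl-3-methyl-2-vinylcyclopent-2-en-1-yl)oxy]silane
Conditions: Ph3PCH3Br, KOtBu, THF, 0 °C to rt
Reagents that add atoms: methyltriphenylphosphonium bromide, C[P+](c1ccccc1)(c1ccccc1)c1ccccc1.[Br-]
Why: Wittig methylenation of a non-enolisable enal should give the 2-methyl-1-vinylcyclopentene (C1=C5–C6=C7) without affecting the silyl ether or C4.

Step 5
Reactants: 8 ethyl diazoacetate; 9 (tert-butyldimethylsilyloxy)acetaldehyde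
Product: 10 ethyl 4-(tert-butyldimethylsilyloxy)-2-diazo-3-hydroxybutanoate (racemic)
Conditions: DBU (0.2 equiv), MeCN, rt
Reagents that add atoms: none
Why: Base-catalysed aldol-type addition of the diazoacetate carbanion to the aldehyde; the new carbinol centre is removed in the next step, so its configuration is irrelevant.

Step 6
Reactants: 10 ethyl 4-(tert-butyldimethylsilyloxy)-2-diazo-3-hydroxybutanoate
Product: 12 ethyl (E)-4-(tert-butyldimethylsilyloxy)-2-diazobut-3-enoate, via dichlorophosphate 11 (not isolated)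
Conditions: POCl3, Et3N, CH2Cl2, 0 °C
Reagents that add atoms: none
Why: Dehydration of a β-hydroxy-α-diazo ester by O-phosphorylation and amine-mediated E2 elimination, the standard entry to vinyldiazoacetates; elimination can only run towards C4, and the E enol ether is expected from the less crowded anti-periplanar conformer.

Step 7
Reactants: 7 (R)-triethyl[(1-isopropyl-3-methyl-2-vinylcyclopent-2-en-1-yl)oxy]silane; 12 ethyl (E)-4-(tert-butyldimethylsilyloxy)-2-diazobut-3-enoate
Product: 14 ethyl (1S,4R,10R)-10-(tert-butyldimethylsilyloxy)-4-(triethylsilyloxy)dauca-5,8-dien-14-oate, via cis-divinylcyclopropane 13 (not isolated)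
Conditions: Rh2(S-DOSP)4 (1 mol %), hexanes, −40 °C to rt, slow addition of 12; then 70 °C
Reagents that add atoms: none
Why: Dinitrogen loss from 12 gives a rhodium donor/acceptor vinylcarbenoid that cyclopropanates the only monosubstituted alkene of 7 (C6=C7; the tetrasubstituted ring alkene is inert) with the vinyl donor cis to the cyclopentenyl group, and cis-divinylcyclopropane 13 then undergoes a [3,3] shift that breaks C6–C8 and forms C1–C10, driven by release of cyclopropane strain. The closest known reaction type is the rhodium(II)-catalysed tandem cyclopropanation/Cope rearrangement of vinyldiazoacetates with dienes, including 2-methyl-1-vinylcycloalkenes that deliver an angular methyl group. The seven-membered ring closes by this sigmatropic ring expansion of the three-membered ring through the obligatory boat transition state, a formal (4+3) cycloaddition. In the boat the E-silyloxy group on C10 and the ring CH2 (C2) on C1 are both exo, so the C10 oxygen ends trans to the C1 methyl; the absolute sense at C1 and C10 follows from the configuration of 13, which the chiral catalyst sets in the cyclopropanation (Rh2(S-DOSP)4 by the usual model for these catalysts), the remote C4 centre having little say. The step needs carbenoid rather than vinylogous reactivity and a retained E enol ether, which the hydrocarbon solvent, the dirhodium carboxylate and the E-substituted vinyl terminus favour, and heating is expected to be needed because the C1 methyl points inward in the boat.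

Step 8
Reactants: 14 ethyl (1S,4R,10R)-10-(tert-butyldimethylsilyloxy)-4-(triethylsilyloxy)dauca-5,8-dien-14-oate
Product: 15 ethyl (1S,4R,10R)-4,10-dihydroxydauca-5,8-dien-14-oate
Conditions: HF·pyridine, pyridine, THF, 0 °C to rt
Reagents that add atoms: none
Why: Fluoride-driven cleavage of both silyl ethers under buffered conditions that should not ionise the tertiary allylic alcohol; the C10 hydroxyl is trans to the ester across C8=C9 and cannot lactonise, and no stereocentre is touched.

Step 9
Reactants: 15 ethyl (1S,4R,10R)-4,10-dihydroxydauca-5,8-dien-14-oate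
Product: 17 ethyl (1S,4R,5R,6S,10R)-4-hydroxy-6,10-(dimethylsilanediyloxy)dauc-8-en-14-oate (SiMe2 bonded to C6 and to O10, both on the α-face), via hydrosilyl ether 16 (not isolated)
Conditions: Me2SiHCl (1.1 equiv), Et3N, CH2Cl2, 0 °C; then Karstedt catalyst (1 mol %), toluene, 60 °C
Reagents that add atoms: chlorodimethylsilane, C[SiH](C)Cl
Why: Tamao–Ito intramolecular hydrosilylation: only the secondary C10 hydroxyl is silylated, its tether can reach only C6 (6-endo, since C5 is fully substituted and the enoate alkene is electron-poor), and syn addition of Si–H from the 10α-oxygen puts H5 on the concave α-face (trans ring fusion) and silicon on C6 as the 6α-oxygen precursor, a face that external reagents would not choose.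

Step 10
Reactants: 17 ethyl (1S,4R,5R,6S,10R)-4-hydroxy-6,10-(dimethylsilanediyloxy)dauc-8-en-14-oate
Product: 18 (1S,4R,5R,6S,10R)-6,10-(dimethylsilanediyloxy)dauc-8-ene-4,14-diol
Conditions: DIBAL-H, CH2Cl2, −78 °C
Reagents that add atoms: none
Why: 1,2-Reduction of the α,β-unsaturated ester to the primary allylic alcohol by DIBAL-H, with the cyclic siloxane (which masks both O10 and C6) and the tertiary alcohol inert at low temperature.

Step 11
Reactants: 18 (1S,4R,5R,6S,10R)-6,10-(dimethylsilanediyloxy)dauc-8-ene-4,14-diol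
Product: 21 (1S,4R,5S,6S,10R)-dauc-8-ene-4,6,10-triol, via allylic mesylate 19 (not isolated), via methyl oxasilinane 20 (not isolated)
Conditions: MsCl, Et3N, CH2Cl2, −40 °C; LiEt3BH, THF, −78 to 0 °C; then KF, KHCO3, 30% H2O2, THF/MeOH, 40 °C
Reagents that add atoms: hydrogen peroxide, OO
Why: Mesylation of the only reactive (primary allylic) hydroxyl and SN2 hydride displacement turn C14 into the methyl group while the siloxane keeps O10 and C6 out of reach of the allylic electrophile, and the peroxide work-up then performs the Tamao–Kumada oxidation of the C6–Si bond with retention, releasing the 6α- and 10α-hydroxyls.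

Step 12
Reactants: 21 (1S,4R,5S,6S,10R)-dauc-8-ene-4,6,10-triol; 22 angelic acid (2.5 equiv)
Product: 24 (1S,4R,5S,6S,10R)-4-hydroxydauc-8-ene-6,10-diyl bis[(Z)-2-methylbut-2-enoate], via mixed anhydride 23 (not isolated)
Conditions: 2,4,6-trichlorobenzoyl chloride, Et3N, toluene, rt; then 21, 80 °C
Reagents that add atoms: none
Why: Yamaguchi mixed-anhydride acylation without a nucleophilic catalyst, the conditions known to transfer the angeloyl group without Z to E isomerisation; both secondary hydroxyls should react while the tertiary C4 hydroxyl is too hindered.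

Compound list
1 | (S)-(+)-terpinen-4-ol | CC1=CC[C@](O)(C(C)C)CC1 | starting material
2 | (S)-triethyl[(1-isopropyl-4-methylcyclohex-3-en-1-yl)oxy]silane | CC1=CC[C@](O[Si](CC)(CC)CC)(C(C)C)CC1 | intermediate
3 | ozonide of 2 (formed in the flask, ring-carbon configurations not defined) | CC12CC[C@@](O[Si](CC)(CC)CC)(C(C)C)CC(OO1)O2 | intermediate
4 | (S)-3-isopropyl-6-oxo-3-(triethylsilyloxy)heptanal | O=CC[C@](O[Si](CC)(CC)CC)(C(C)C)CCC(C)=O | intermediate
5 | aldol adduct, 2-hydroxy-5-isopropyl-2-methyl-5-(triethylsilyloxy)cyclopentane-1-carbaldehyde (formed in the flask, C5 as in 4) | O=CC1C(C)(O)CC[C@@]1(O[Si](CC)(CC)CC)C(C)C | intermediate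
6 | (R)-5-isopropyl-2-methyl-5-(triethylsilyloxy)cyclopent-1-ene-1-carbaldehyde | O=CC1=C(C)CC[C@@]1(O[Si](CC)(CC)CC)C(C)C | intermediate
7 | (R)-triethyl[(1-isopropyl-3-methyl-2-vinylcyclopent-2-en-1-yl)oxy]silane | C=CC1=C(C)CC[C@@]1(O[Si](CC)(CC)CC)C(C)C | intermediate
8 | ethyl diazoacetate | CCOC(=O)C=[N+]=[N-] | starting material
9 | (tert-butyldimethylsilyloxy)acetaldehyde | O=CCO[Si](C)(C)C(C)(C)C | starting material
10 | ethyl 4-(tert-butyldimethylsilyloxy)-2-diazo-3-hydroxybutanoate (racemic) | CCOC(=O)C(=[N+]=[N-])C(O)CO[Si](C)(C)C(C)(C)C | intermediate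
11 | dichlorophosphate of 10 (formed in the flask) | CCOC(=O)C(=[N+]=[N-])C(OP(=O)(Cl)Cl)CO[Si](C)(C)C(C)(C)C | intermediate
12 | ethyl (E)-4-(tert-butyldimethylsilyloxy)-2-diazobut-3-enoate | CCOC(=O)C(=[N+]=[N-])/C=C/O[Si](C)(C)C(C)(C)C | intermediate
13 | ethyl (1R,2S)-1-[(E)-2-(tert-butyldimethylsilyloxy)ethenyl]-2-[(5R)-5-isopropyl-2-methyl-5-(triethylsilyloxy)cyclopent-1-en-1-yl]cyclopropane-1-carboxylate, the two alkenyl groups cis (formed in the flask) | CCOC(=O)[C@]1(/C=C/O[Si](C)(C)C(C)(C)C)C[C@H]1C1=C(C)CC[C@@]1(O[Si](CC)(CC)CC)C(C)C | intermediate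
14 | ethyl (1S,4R,10R)-10-(tert-butyldimethylsilyloxy)-4-(triethylsilyloxy)dauca-5,8-dien-14-oate | CCOC(=O)C1=C[C@@H](O[Si](C)(C)C(C)(C)C)[C@@]2(C)CC[C@@](O[Si](CC)(CC)CC)(C(C)C)C2=CC1 | intermediate
15 | ethyl (1S,4R,10R)-4,10-dihydroxydauca-5,8-dien-14-oate | CCOC(=O)C1=C[C@@H](O)[C@@]2(C)CC[C@@](O)(C(C)C)C2=CC1 | intermediate
16 | ethyl (1S,4R,10R)-10-(dimethylsilyloxy)-4-hydroxydauca-5,8-dien-14-oate (formed in the flask) | CCOC(=O)C1=C[C@@H](O[SiH](C)C)[C@@]2(C)CC[C@@](O)(C(C)C)C2=CC1 | intermediate
17 | ethyl (1S,4R,5R,6S,10R)-4-hydroxy-6,10-(dimethylsilanediyloxy)dauc-8-en-14-oate | CCOC(=O)C1=C[C@@H](O[Si]3(C)C)[C@@]2(C)CC[C@@](O)(C(C)C)[C@@H]2[C@@H]3C1 | intermediate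
18 | (1S,4R,5R,6S,10R)-6,10-(dimethylsilanediyloxy)dauc-8-ene-4,14-diol | OCC1=C[C@@H](O[Si]3(C)C)[C@@]2(C)CC[C@@](O)(C(C)C)[C@@H]2[C@@H]3C1 | intermediate
19 | 14-methanesulfonate of 18 (formed in the flask) | CS(=O)(=O)OCC1=C[C@@H](O[Si]3(C)C)[C@@]2(C)CC[C@@](O)(C(C)C)[C@@H]2[C@@H]3C1 | intermediate
20 | (1S,4R,5R,6S,10R)-6,10-(dimethylsilanediyloxy)dauc-8-en-4-ol (formed in the flask) | CC1=C[C@@H](O[Si]3(C)C)[C@@]2(C)CC[C@@](O)(C(C)C)[C@@H]2[C@@H]3C1 | intermediate
21 | (1S,4R,5S,6S,10R)-dauc-8-ene-4,6,10-triol (4β,6α,10α) | CC1=C[C@@H](O)[C@@]2(C)CC[C@@](O)(C(C)C)[C@@H]2[C@@H](O)C1 | intermediate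
22 | angelic acid, (Z)-2-methylbut-2-enoic acid | C/C=C(/C)C(=O)O | starting material
23 | angelic 2,4,6-trichlorobenzoic anhydride (formed in the flask) | C/C=C(/C)C(=O)OC(=O)c1c(Cl)cc(Cl)cc1Cl | intermediate
24 | (1S,4R,5S,6S,10R)-4-hydroxydauc-8-ene-6,10-diyl bis[(Z)-2-methylbut-2-enoate] | C/C=C(/C)C(=O)O[C@H]1CC(C)=C[C@@H](OC(=O)/C(C)=C\C)[C@@]2(C)CC[C@@](O)(C(C)C)[C@H]12 | target

Total steps: 12. Longest linear sequence: 10 steps (1–4, then 7–12); the diazo component takes steps 5–6.

Steps most likely to fail

Step 7. The silyloxy donor may divert the rhodium vinylcarbenoid to attack at its vinylogous carbon, the enol ether geometry may erode before the Cope shift, or the catalyst may be mismatched with the C4 centre in the cyclopropanation. (Were only the sense of induction wrong, the antipodal catalyst would be tried first.) The fallback introduces the C10 oxygen after the annulation instead of with it. Setting out from 7 and 8, DBU-catalysed addition of 8 to acetaldehyde should give ethyl 2-diazo-3-hydroxybutanoate F1, which POCl3/Et3N dehydrates to ethyl 2-diazobut-3-enoate F2. Rhodium-catalysed cyclopropanation of 7 with F2 should give the cis-divinylcyclopropane F3, whose Cope rearrangement gives the C10-unsubstituted dienyl ester F4. Selenium dioxide/tert-butyl hydroperoxide oxidation at the γ-position of the enoate, on the exo face anti to the C1 methyl, should give the 10α-alcohol F5; the C5=C6 bond has no allylic hydrogen at its substituted end. TBSOTf/2,6-lutidine then returns the route to 14.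

Step 9. The 6-endo hydrosilylation may not engage: platinum hydride may instead migrate the skipped diene into conjugation with the ester, or partial silylation of the tertiary C4 hydroxyl may deliver silicon on the wrong (β) face. The fallback moves the anchor to C14 and the delivery to the 6-exo mode. Setting out from 14, DIBAL-H reduction should give the allylic alcohol F6. Silylation of its only hydroxyl with Me2SiHCl and platinum-catalysed hydrosilylation of C5=C6 from the α-face, over which C14 lies in the boat conformer, should give the oxasilinane F7, which LiAlH4 opens to the hydroxy silane F8. Mesylation, LiEt3BH reduction and Tamao oxidation in the peroxide work-up should give the 6α-alcohol F9, and HF·pyridine returns the route to 21.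

Step 12. The angeloyl group may isomerise from Z to E (tiglate) during acyl transfer, and acylation of the neopentyl C10 hydroxyl may stay incomplete. The fallback builds the Z alkenes on the ester instead of transferring them. Setting out from 21, DCC/DMAP esterification of both secondary hydroxyls with 2-[bis(2,2,2-trifluoroethoxy)phosphoryl]propanoic acid should give the bis(phosphonopropionate) F10. A double Still–Gennari olefination (KHMDS, 18-crown-6, acetaldehyde, THF, −78 °C) then forms both (Z)-2-methylbut-2-enoates in place and returns the route at 24.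

Further compounds
F1 | step 7 | ethyl 2-diazo-3-hydroxybutanoate (racemic) | CCOC(=O)C(=[N+]=[N-])C(C)O
F2 | step 7 | ethyl 2-diazobut-3-enoate | CCOC(=O)C(=[N+]=[N-])C=C
F3 | step 7 | ethyl (1S,2S)-1-ethenyl-2-[(5R)-5-isopropyl-2-methyl-5-(triethylsilyloxy)cyclopent-1-en-1-yl]cyclopropane-1-carboxylate, alkenyl groups cis | CCOC(=O)[C@]1(C=C)C[C@H]1C1=C(C)CC[C@@]1(O[Si](CC)(CC)CC)C(C)C
F4 | step 7 | ethyl (1R,4R)-4-(triethylsilyloxy)dauca-5,8-dien-14-oate | CCOC(=O)C1=CC[C@@]2(C)CC[C@@](O[Si](CC)(CC)CC)(C(C)C)C2=CC1
F5 | step 7 | ethyl (1S,4R,10R)-10-hydroxy-4-(triethylsilyloxy)dauca-5,8-dien-14-oate | CCOC(=O)C1=C[C@@H](O)[C@@]2(C)CC[C@@](O[Si](CC)(CC)CC)(C(C)C)C2=CC1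
F6 | step 9 | (1S,4R,10R)-10-(tert-butyldimethylsilyloxy)-4-(triethylsilyloxy)dauca-5,8-dien-14-ol | OCC1=C[C@@H](O[Si](C)(C)C(C)(C)C)[C@@]2(C)CC[C@@](O[Si](CC)(CC)CC)(C(C)C)C2=CC1
F7 | step 9 | (1S,4R,5R,6S,10R)-10-(tert-butyldimethylsilyloxy)-4-(triethylsilyloxy)-6,14-(dimethylsilanediyloxy)dauc-8-ene (SiMe2 bonded to C6 and to O14) | C[Si]1(C)OCC2=C[C@@H](O[Si](C)(C)C(C)(C)C)[C@@]3(C)CC[C@@](O[Si](CC)(CC)CC)(C(C)C)[C@@H]3[C@@H]1C2
F8 | step 9 | (1S,4R,5R,6S,10R)-10-(tert-butyldimethylsilyloxy)-6-(dimethylsilyl)-4-(triethylsilyloxy)dauc-8-en-14-ol | OCC1=C[C@@H](O[Si](C)(C)C(C)(C)C)[C@@]2(C)CC[C@@](O[Si](CC)(CC)CC)(C(C)C)[C@@H]2[C@@H]([SiH](C)C)C1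
F9 | step 9 | (1S,4R,5S,6S,10R)-10-(tert-butyldimethylsilyloxy)-4-(triethylsilyloxy)dauc-8-en-6-ol | CC1=C[C@@H](O[Si](C)(C)C(C)(C)C)[C@@]2(C)CC[C@@](O[Si](CC)(CC)CC)(C(C)C)[C@@H]2[C@@H](O)C1
F10 | step 12 | (1S,4R,5S,6S,10R)-4-hydroxydauc-8-ene-6,10-diyl bis{2-[bis(2,2,2-trifluoroethoxy)phosphoryl]propanoate} (phosphonate-bearing carbons not defined) | CC1=C[C@@H](OC(=O)C(C)P(=O)(OCC(F)(F)F)OCC(F)(F)F)[C@@]2(C)CC[C@@](O)(C(C)C)[C@@H]2[C@@H](OC(=O)C(C)P(=O)(OCC(F)(F)F)OCC(F)(F)F)C1
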